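**Retrosynthetic overview**
1. Numbering as in drimanes (ring A: C1–C5 and C10; ring B: C5–C10; C11 on C9, C12 on C8; β = face of the C10 methyl). The C11/C12 dialdehyde and the 1β-(Z)-cinnamate are end-game adjustments of a tricyclic 11-menthyloxy-12,11-olide that already holds ring B.
2. Key disconnection: ring B is opened at C5–C6 and at C7=C8. Forward, a vinyl ether on the tertiary allylic C3–O of ring A undergoes Claisen rearrangement (C5–C6), and the aldehyde released is closed onto the α-phosphono lactone carbon C8 by intramolecular Horner–Wadsworth–Emmons olefination (C7=C8), in one flask.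
3. Enabling feature: the tetrasubstituted C3=C4 double bond of ring A next to the C5 ring-fusion stereocentre is the retron of a [3,3] shift from a C3–O–vinyl group (C3 chirality passes to C5, the alkene is fixed at C3=C4). The C7=C8 enal flanked by C9–C11 is an alkylidene-succinaldehyde unit, the retron of an olefination at C8.
4. The monocyclic precursor comes from a Diels–Alder/retro-aldol sequence between a Birch-derived 1-methoxycyclohexa-1,3-diene and (5R)-5-(l-menthyloxy)furan-2(5H)-one (the only purchased stereocentre; it sets C10 and C9), then substrate-controlled C1 oxygenation (conjugate borylation) and methyl addition at C3.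
5. Order of ring formation: ring A (from 2,4-dimethylanisole) → butyrolactone appended at C10 → ring B (key step) → lactone opened to the dialdehyde.

Key step: step 10

Remark: the same atom labels are used for the monocyclic precursors; the lactone α-carbon (C8) of 13, 14 and 15 is drawn as the trans epimer, although it is configurationally labile and is lost in step 10; 4 is taken to be commercially available.

Step 1
Reactants: 1 2,4-dimethylanisole
Product: 2 1-methoxy-2,4-dimethylcyclohexa-1,4-diene
Conditions: Li, NH3 (l), THF, t-BuOH, −78 → −33 °C; NH4Cl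
Reagents that add atoms: none
Why: Birch reduction of an alkyl anisole leaves the two double bonds on the carbons that carry the methoxy and alkyl groups, so the 1,4-diene with a tetrasubstituted enol ether should form regioselectively; no stereocentre arises.

Step 2
Reactants: 2 1-methoxy-2,4-dimethylcyclohexa-1,4-diene
Product: 3 1-methoxy-2,4-dimethylcyclohexa-1,3-diene
Conditions: KOtBu (cat.), DMSO, 25 °C
Reagents that add atoms: none
Why: Base-mediated prototropic isomerization of a 2,5-dihydroanisole moves the isolated olefin into conjugation with the enol ether, and the most substituted 1-alkoxy-1,3-diene should be the thermodynamic isomer; the product is achiral.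

Step 3
Reactants: 3 1-methoxy-2,4-dimethylcyclohexa-1,3-diene; 4 (5R)-5-[(1R,2S,5R)-menthyloxy]furan-2(5H)-one
Product: 6 (4S)-2,4-dimethyl-4-[(2R,3S)-2-(l-menthyloxy)-5-oxooxolan-3-yl]cyclohex-2-en-1-one, via Diels–Alder adduct 5 (not isolated)
Conditions: toluene, BHT (cat.), 110 °C, sealed tube; then TsOH·H2O (cat.), acetone/H2O, 45 °C
Reagents that add atoms: water, O
Why: A normal-demand Diels–Alder reaction should join the methyl-bearing terminus of the 1-alkoxydiene to the β-carbon of the butenolide (alkoxy-directed regiochemistry), on the face anti to the menthyloxy group and endo, which sets C10 and C9 in absolute and relative terms, and acid then promotes a retro-aldol (Grob-type) fragmentation of the β-methoxy lactone, the bridgehead methoxy group pushing out the lactone enol, to unveil the 4,4-disubstituted cyclohexenone after hydrolysis of the oxocarbenium ion.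

Step 4
Reactants: 6 enone lactone
Product: 7 (4S)-2,4-dimethyl-4-[(2R,3S)-2-(l-menthyloxy)-5-oxooxolan-3-yl]cyclohexa-2,5-dien-1-one
Conditions: DDQ, 1,4-dioxane, 100 °C
Reagents that add atoms: none
Why: DDQ dehydrogenation of a cyclohex-2-enone with a quaternary γ-carbon can only occur across C1–C2 and should give the cross-conjugated dienone, as in the 4-en-3-one to 1,4-dien-3-one conversion; no stereocentre is affected.

Step 5
Reactants: 7 cross-conjugated dienone
Product: 9 (4S,5R)-5-hydroxy-2,4-dimethyl-4-[(2R,3S)-2-(l-menthyloxy)-5-oxooxolan-3-yl]cyclohex-2-en-1-one, via β-boryl ketone 8 (not isolated)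
Conditions: CuCl (cat.), Xantphos (cat.), KOtBu (cat.), B2pin2, MeOH, THF, 0 °C; then 30 % H2O2, pH 7 phosphate buffer, 0 °C
Reagents that add atoms: bis(pinacolato)diboron, CC1(C)OB(OC1(C)C)B1OC(C)(C)C(C)(C)O1 (boron of 8); hydrogen peroxide, OO (hydroxyl oxygen of 9)
Why: Copper-catalysed conjugate borylation should select the unsubstituted enone arm over the α-methylated one and the face of the flat dienone opposite the bulky lactone on C10 (the methyl face), and oxidation of the C–B bond with retention then gives the 1β-alcohol.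

Step 6
Reactants: 9 β-hydroxy enone
Product: 10 1β-triethylsilyl ether of 9
Conditions: Et3SiOTf, 2,6-lutidine, CH2Cl2, −78 °C
Reagents that add atoms: triethylsilyl trifluoromethanesulfonate, CC[Si](CC)(CC)OS(=O)(=O)C(F)(F)F
Why: Silylation of the β-hydroxy ketone with a silyl triflate and a hindered pyridine base at low temperature is a standard protection that avoids β-elimination; no stereocentre changes.

Step 7
Reactants: 10 silyloxy enone
Product: 11 tertiary allylic alcohol (C3: OH β, CH3 α)
Conditions: MeLi, CeCl3, THF, −78 °C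
Reagents that add atoms: methyllithium, [Li]C
Why: The organocerium reagent should add 1,2 to the enone carbonyl in preference to the lactone and without enolization, by axial attack trans to the equatorial C1 silyloxy group of the half-chair, which places the new C3 oxygen on the β face (cis to C1–O and to the C10 methyl).

Step 8
Reactants: 11 tertiary allylic alcohol
Product: 12 vinyl ether of 11 (C3–O–CH=CH2)
Conditions: vinyl acetate, [Ir(cod)Cl]2 (cat.), Na2CO3, toluene, 90 °C
Reagents that add atoms: vinyl acetate, CC(=O)OC=C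
Why: Iridium-catalysed transfer vinylation from vinyl acetate converts alcohols, including tertiary ones, into vinyl ethers under weakly basic conditions that should leave lactone, acetal and silyl ether untouched; no stereocentre changes.

Step 9
Reactants: 12 allyl vinyl ether
Product: 14 α-(diethoxyphosphoryl) lactone of 12, via diethyl phosphonite 13 (not isolated)
Conditions: LiN(iPr)2, THF, −78 °C; ClP(OEt)2, −78 → 0 °C; then 30 % H2O2, 0 °C
Reagents that add atoms: diethyl chlorophosphite, CCOP(Cl)OCC; hydrogen peroxide, OO (phosphoryl oxygen)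
Why: The lactone α-methylene is the only acidic C–H, so its lithium enolate should be C-phosphinylated by the chlorophosphite and the phosphonite oxidized to the α-phosphono lactone (enolate phosphinylation–oxidation); the new C8 centre is labile and is lost in step 10.

Step 10
Reactants: 14 allyl vinyl ether phosphonate
Product: 16 tricyclic 1β-(triethylsilyloxy)-11-(l-menthyloxy)-3,7-diene-12,11-olide, via Claisen aldehyde 15 (not isolated)
Conditions: toluene, iPr2NEt (0.2 equiv), 170 °C, sealed tube; cool to 0 °C; then LiCl, iPr2NEt, MeCN, 0 → 23 °C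
Reagents that add atoms: none
Why: On heating, the allyl vinyl ether should undergo a concerted suprafacial [3,3]-sigmatropic (Claisen) rearrangement that forms C5–C6, breaks C3–O and moves the double bond to C3=C4, and the aldehyde 15 so released is then trapped by the lithium-chelated phosphonate carbanion at C8 in an intramolecular Horner–Wadsworth–Emmons olefination that forms C7=C8; the closest known reactions are the thermal Claisen rearrangement of tertiary allyl vinyl ethers and the LiCl/amine olefination of α-phosphono-γ-butyrolactones with aldehydes. Ring B is closed in the olefination by a 6-(enolexo)-exo-trig addition of the C8 carbanion to the C7 aldehyde followed by syn-elimination of diethyl phosphate, the ring itself holding C6 and C9 cis across C7=C8. The only new stereocentre, C5, is set by chirality transfer: the C3–O bond lies on the β face, so C6 is delivered to the β face of C5 (H-5 α) while the C3 stereocentre is erased. C9 and C10 are untouched, and since the C5 and C10 side chains are then trans on ring A, the 5α,10β (trans) ring fusion should result. The step needs the [3,3] shift to win over loss of the tertiary vinyloxy group and the olefination to occur only at C8; C5 is the single allylic terminus open to the pericyclic path, the amine buffer keeps acid away, and the doubly activated C8–H is the only proton that LiCl/iPr2NEt can remove, so C9 should not epimerize.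

Step 11
Reactants: 16 tricyclic lactone
Product: 18 1β,11,12-triol (5α-H, 9α-H, 10β-CH3, 3,7-diene), via silyl ether diol 17 (not isolated)
Conditions: LiAlH4, THF, 0 → 23 °C; then AcOH/THF/H2O, 23 °C
Reagents that add atoms: none
Why: Hydride reduction of the unsaturated lactone should open it to the enal and the hemiacetal, which expels menthol, and both aldehydes are reduced 1,2 to the allylic 11,12-diol (lactone-to-diol reduction) without touching C9, and mild aqueous acid then cleaves the secondary triethylsilyl ether.

Step 12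
Reactants: 18 triol
Product: 19 11,12-bis(tert-butyldimethylsilyl) ether with free 1β-OH
Conditions: tBuMe2SiCl (2.2 equiv), imidazole, DMF, 0 °C
Reagents that add atoms: tert-butyldimethylsilyl chloride, CC(C)(C)[Si](C)(C)Cl
Why: The two primary hydroxyls should silylate far faster than the neopentyl-type secondary C1–OH, so selective bis-silylation is expected.

Step 13
Reactants: 19 bis-silyl ether alcohol; 20 3-phenylpropiolic acid
Product: 21 1β-(3-phenylpropioloyl) ester of 19
Conditions: DIC, DMAP, CH2Cl2, 0 → 23 °C
Reagents that add atoms: none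
Why: Carbodiimide/DMAP (Steglich) esterification should acylate the remaining secondary alcohol with retention at C1, and the alkynoic acid postpones the question of olefin geometry.

Step 14
Reactants: 21 phenylpropiolate
Product: 22 1β-(Z)-cinnamate bis-silyl ether
Conditions: H2 (1 atm), Pd/CaCO3 poisoned with Pb(OAc)2 (Lindlar), quinoline, EtOAc, 23 °C
Reagents that add atoms: none
Why: Lindlar semihydrogenation adds hydrogen syn to the conjugated alkyne and should stop at the (Z)-cinnamate, the tri- and tetrasubstituted ring olefins being inert to the poisoned catalyst.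

Step 15
Reactants: 22 (Z)-cinnamate bis-silyl ether
Product: 23 1β-(Z)-cinnamoyloxy-11,12-diol
Conditions: HF·pyridine, pyridine, THF, 0 → 23 °C
Reagents that add atoms: none
Why: Buffered fluoride should cleave the two primary silyl ethers without acyl migration or ester cleavage (desilylation).

Step 16
Reactants: 23 diol
Product: 24 target dialdehyde
Conditions: (COCl)2, DMSO, CH2Cl2, −78 °C; then iPr2NEt, −78 → −30 °C
Reagents that add atoms: none
Why: In the Swern oxidation both alkoxysulfonium ions are formed before base is added, so the 1,4-diol should go to the dialdehyde and not to a lactol or lactone, and the hindered amine at low temperature should leave the epimerizable C9 centre and the (Z)-ester untouched.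

**Compound list**
1 | 2,4-dimethylanisole | COc1ccc(C)cc1C | starting material
2 | 1-methoxy-2,4-dimethylcyclohexa-1,4-diene | COC1=C(C)CC(C)=CC1 | intermediate
3 | 1-methoxy-2,4-dimethylcyclohexa-1,3-diene | COC1=C(C)C=C(C)CC1 | intermediate
4 | (5R)-5-{[(1R,2S,5R)-2-isopropyl-5-methylcyclohexyl]oxy}furan-2(5H)-one | O=C1C=C[C@H](O[C@@H]2C[C@H](C)CC[C@H]2C(C)C)O1 | starting material
5 | endo, anti Diels–Alder adduct: bicyclo[2.2.2]oct-5-ene with bridgehead OCH3 (C3) and bridgehead CH3 (C10), cis-fused across C8–C9 to the menthyloxy-γ-butyrolactone (C12=O on C8, acetal C11 on C9, lactone syn to the C4=C5 bridge, C10 trans to the menthyloxy group) | CO[C@@]12CC[C@@](C)(C=C1C)[C@H]3[C@H](O[C@@H]4C[C@H](C)CC[C@H]4C(C)C)OC(=O)[C@H]32 | intermediate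
6 | (4S)-2,4-dimethyl-4-[(2R,3S)-2-(l-menthyloxy)-5-oxooxolan-3-yl]cyclohex-2-en-1-one | CC1=C[C@](C)(CCC1=O)[C@@H]2CC(=O)O[C@H]2O[C@@H]3C[C@H](C)CC[C@H]3C(C)C | intermediate
7 | (4S)-2,4-dimethyl-4-[(2R,3S)-2-(l-menthyloxy)-5-oxooxolan-3-yl]cyclohexa-2,5-dien-1-one | CC1=C[C@](C)(C=CC1=O)[C@@H]2CC(=O)O[C@H]2O[C@@H]3C[C@H](C)CC[C@H]3C(C)C | intermediate
8 | β-boryl ketone: 1β-(pinacolboryl) analogue of 9 | CC1=C[C@](C)([C@H](B2OC(C)(C)C(C)(C)O2)CC1=O)[C@@H]3CC(=O)O[C@H]3O[C@@H]4C[C@H](C)CC[C@H]4C(C)C | intermediate
9 | (4S,5R)-5-hydroxy-2,4-dimethyl-4-[(2R,3S)-2-(l-menthyloxy)-5-oxooxolan-3-yl]cyclohex-2-en-1-one (C1–OH β, cis to the C10 methyl) | CC1=C[C@](C)([C@H](O)CC1=O)[C@@H]2CC(=O)O[C@H]2O[C@@H]3C[C@H](C)CC[C@H]3C(C)C | intermediate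
10 | 1β-triethylsilyl ether of 9 | CC1=C[C@](C)([C@H](O[Si](CC)(CC)CC)CC1=O)[C@@H]2CC(=O)O[C@H]2O[C@@H]3C[C@H](C)CC[C@H]3C(C)C | intermediate
11 | tertiary allylic alcohol: 1,2,4-trimethyl-4-(lactonyl)-5-(triethylsilyloxy)cyclohex-2-en-1-ol with C3–OH, C1–OSiEt3 and C10–CH3 all β | CC1=C[C@](C)([C@H](O[Si](CC)(CC)CC)C[C@]1(C)O)[C@@H]2CC(=O)O[C@H]2O[C@@H]3C[C@H](C)CC[C@H]3C(C)C | intermediate
12 | vinyl ether of 11 (C3β–O–CH=CH2) | CC1=C[C@](C)([C@H](O[Si](CC)(CC)CC)C[C@]1(C)OC=C)[C@@H]2CC(=O)O[C@H]2O[C@@H]3C[C@H](C)CC[C@H]3C(C)C | intermediate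
13 | diethyl phosphonite at lactone carbon C8 of 12 (trans to C10) | CC1=C[C@](C)([C@H](O[Si](CC)(CC)CC)C[C@]1(C)OC=C)[C@@H]2[C@@H](P(OCC)OCC)C(=O)O[C@H]2O[C@@H]3C[C@H](C)CC[C@H]3C(C)C | intermediate
14 | diethyl phosphonate at lactone carbon C8 of 12 (trans to C10) | CC1=C[C@](C)([C@H](O[Si](CC)(CC)CC)C[C@]1(C)OC=C)[C@@H]2[C@@H](P(=O)(OCC)OCC)C(=O)O[C@H]2O[C@@H]3C[C@H](C)CC[C@H]3C(C)C | intermediate
15 | Claisen aldehyde: ring A with C3=C4 (both methylated), C5β–CH2CHO (H-5 α), C10 carrying CH3 (β) and the phosphono lactone, C1β–OSiEt3 | CC1=C(C)[C@H](CC=O)[C@@](C)([C@@H]2[C@@H](P(=O)(OCC)OCC)C(=O)O[C@H]2O[C@@H]3C[C@H](C)CC[C@H]3C(C)C)[C@H](O[Si](CC)(CC)CC)C1 | intermediate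
16 | tricyclic 3,7-diene-12,11-olide: 1β-OSiEt3, 5α-H, 9α-H, 10β-CH3, lactone C=O (C12) on C8, acetal C11 on C9 with the l-menthyloxy group trans to C10 | CC1=C(C)[C@@H]2CC=C3C(=O)O[C@@H](O[C@@H]4C[C@H](C)CC[C@H]4C(C)C)[C@@H]3[C@@]2(C)[C@H](O[Si](CC)(CC)CC)C1 | intermediate
17 | 1β-(triethylsilyloxy)-11,12-diol | CC1=C(C)[C@@H]2CC=C(CO)[C@H](CO)[C@@]2(C)[C@H](O[Si](CC)(CC)CC)C1 | intermediate
18 | 1β,11,12-triol | CC1=C(C)[C@@H]2CC=C(CO)[C@H](CO)[C@@]2(C)[C@H](O)C1 | intermediate
19 | 11,12-bis(tert-butyldimethylsilyloxy)-1β-ol | CC1=C(C)[C@@H]2CC=C(CO[Si](C)(C)C(C)(C)C)[C@H](CO[Si](C)(C)C(C)(C)C)[C@@]2(C)[C@H](O)C1 | intermediate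
20 | 3-phenylpropiolic acid | OC(=O)C#Cc1ccccc1 | starting material
21 | 1β-(3-phenylpropioloyl) ester of 19 | CC1=C(C)[C@@H]2CC=C(CO[Si](C)(C)C(C)(C)C)[C@H](CO[Si](C)(C)C(C)(C)C)[C@@]2(C)[C@H](OC(=O)C#Cc2ccccc2)C1 | intermediate
22 | 1β-(Z)-cinnamate of 19 | CC1=C(C)[C@@H]2CC=C(CO[Si](C)(C)C(C)(C)C)[C@H](CO[Si](C)(C)C(C)(C)C)[C@@]2(C)[C@H](OC(=O)/C=C\c2ccccc2)C1 | intermediate
23 | 1β-(Z)-cinnamoyloxy-11,12-diol | CC1=C(C)[C@@H]2CC=C(CO)[C@H](CO)[C@@]2(C)[C@H](OC(=O)/C=C\c2ccccc2)C1 | intermediate
24 | target: 1β-(Z)-cinnamoyloxy-11,12-dialdehyde (drimane numbering 1R,5S,9R,10S) | CC1=C(C)[C@@H]2CC=C(C=O)[C@H](C=O)[C@@]2(C)[C@H](OC(=O)/C=C\c2ccccc2)C1 | target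

**Summary**
Total step count: 16. Longest linear sequence: 16 steps (1 → 24); 4 and 20 enter as purchased components.

**Steps most likely to fail**

Step 10. Loss of the tertiary vinyloxy group by thermal elimination to a ring-A diene may compete with the sigmatropic shift, whose bond-forming terminus C5 sits next to the quaternary C10. The fallback sets out from 11 and returns at 15. Alcohol 11 is heated with N,N-dimethylacetamide dimethyl acetal (xylene, 140 °C) in an Eschenmoser–Claisen rearrangement, which uses the same suprafacial C3→C5 transfer at lower temperature and without an isolated vinyl ether, and should give the γ,δ-unsaturated N,N-dimethylamide F6. Lactone phosphonylation as in step 9 (the lactone α-C–H is far more acidic than that of the amide) gives the phosphono amide F7. Cp2Zr(H)Cl then reduces the tertiary amide selectively to aldehyde 15, which is closed to 16 with LiCl/iPr2NEt.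

Step 8. Transfer vinylation of the hindered tertiary allylic alcohol may stall, or be outrun by ionization and dehydration of the alcohol. The fallback sets out from 11 and returns at 14. The potassium alkoxide of 11 (KH cat., THF) is added to phenyl vinyl sulfoxide to give the 2-(phenylsulfinyl)ethyl ether F4. Lactone phosphonylation as in step 9 gives the phosphono sulfoxide F5. Thermolysis (NaHCO3, 1,2-dichlorobenzene, 180 °C) eliminates the sulfoxide and forms vinyl ether 14 in the flask, where it rearranges at once to 15; LiCl/iPr2NEt then gives 16.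

Step 3. Cycloaddition between two fully substituted diene termini and a β-substituted butenolide may be slow, and the acid-triggered fragmentation may be accompanied by hydrolysis of the menthyl acetal or by skeletal rearrangement of the bicyclic cation. The fallback sets out from 3 and returns at 6. Diene 3 is hydrolysed (aqueous oxalic acid) to 2,4-dimethylcyclohex-2-en-1-one F1. Its thermodynamic, through-conjugated potassium dienolate (KH, THF) is O-silylated with tBuMe2SiCl to the silyl dienol ether tert-butyl[(2,4-dimethylcyclohexa-1,3-dien-1-yl)oxy]dimethylsilane F2. Cycloaddition with 4 gives the bridgehead silyl ether adduct F3, and Bu4NF buffered with AcOH triggers the retro-aldol fragmentation from the bridgehead alkoxide under non-acidic conditions to give 6.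

Further compounds
F1 | step 3 | 2,4-dimethylcyclohex-2-en-1-one (racemic) | CC1C=C(C)C(=O)CC1
F2 | step 3 | tert-butyl[(2,4-dimethylcyclohexa-1,3-dien-1-yl)oxy]dimethylsilane | CC(C)(C)[Si](C)(C)OC1=C(C)C=C(C)CC1
F3 | step 3 | bridgehead tert-butyldimethylsilyl ether analogue of adduct 5 | CC(C)(C)[Si](C)(C)O[C@@]12CC[C@@](C)(C=C1C)[C@H]3[C@H](O[C@@H]4C[C@H](C)CC[C@H]4C(C)C)OC(=O)[C@H]32
F4 | step 8 | 2-(phenylsulfinyl)ethyl ether of 11 (mixture at sulfur) | CC1=C[C@](C)([C@H](O[Si](CC)(CC)CC)C[C@]1(C)OCCS(=O)c5ccccc5)[C@@H]2CC(=O)O[C@H]2O[C@@H]3C[C@H](C)CC[C@H]3C(C)C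
F5 | step 8 | α-(diethoxyphosphoryl) lactone of F4 | CC1=C[C@](C)([C@H](O[Si](CC)(CC)CC)C[C@]1(C)OCCS(=O)c5ccccc5)[C@@H]2[C@@H](P(=O)(OCC)OCC)C(=O)O[C@H]2O[C@@H]3C[C@H](C)CC[C@H]3C(C)C
F6 | step 10 | C5β–CH2C(=O)N(CH3)2 amide from Eschenmoser–Claisen rearrangement of 11 | CC1=C(C)[C@H](CC(=O)N(C)C)[C@@](C)([C@@H]2CC(=O)O[C@H]2O[C@@H]3C[C@H](C)CC[C@H]3C(C)C)[C@H](O[Si](CC)(CC)CC)C1
F7 | step 10 | α-(diethoxyphosphoryl) lactone of F6 | CC1=C(C)[C@H](CC(=O)N(C)C)[C@@](C)([C@@H]2[C@@H](P(=O)(OCC)OCC)C(=O)O[C@H]2O[C@@H]3C[C@H](C)CC[C@H]3C(C)C)[C@H](O[Si](CC)(CC)CC)C1
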